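**Retrosynthetic overview**

1. The oleate C–O bond, the oxirane (from the prenyl C=C) and the N/O protecting groups are removed first, which leads back to the 3-alkyl-5-prenylindole 27.
2. The strategy rests on the benzene ring of the indole carrying a substituent only at C5: C7a–C7–C6–C5 are taken from a 5-prenyl-2-aminofuran, C3a–C4 from a vinyl group, and N1–C2–C3 is the tether between them.
3. Key disconnections: C3a–C7a and C4–C5 (intramolecular furan Diels–Alder reaction of carbinol 23), then C2–C3 (α-amino organolithium 22 plus vinyl ketone 21).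
4. Ring order: furan (bought); the pyrrole ring and the carbocycle close together in the cycloaddition; the benzene ring and the indole arise by loss of the furan oxygen and the C3 hydroxyl as water; the oxirane comes last.
5. Stereocentres: the side-chain carbon comes from an Evans hydroxymethylation before the indole is built; the oxirane carbon comes from a reagent-controlled Shi epoxidation.

Key step: step 11

Assumption: the target is read as (S) at the side-chain carbon and (S) at the oxirane carbon; tributyl(iodomethyl)stannane, (S)-4-benzyloxazolidin-2-one and the L-fructose-derived Shi ketone are bought.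

**Route**

Step 1
Reactants: 1 2-furoic acid; 2 prenyl bromide
Product: 4 5-(3-methylbut-2-en-1-yl)furan-2-carboxylic acid, via lithium 5-lithiofuran-2-carboxylate 3 (not isolated)
Conditions: LiN(i-Pr)2 (2.2 equiv), THF, −78 °C; then 2, −78 °C → rt; aq. HCl work-up
Reagents that add atoms: none
Why: Two equivalents of the amide base should form the carboxylate and then metalate furan C5 (directed metalation), and the heteroaryllithium should be alkylated at the primary carbon of the allylic bromide (SN2).

Step 2
Reactants: 4 5-(3-methylbut-2-en-1-yl)furan-2-carboxylic acid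
Product: 7 tert-butyl N-[5-(3-methylbut-2-en-1-yl)furan-2-yl]carbamate, via furoyl azide 5 (not isolated), via furyl isocyanate 6 (not isolated)
Conditions: (PhO)2P(O)N3, Et3N, t-BuOH/toluene, 90 °C
Reagents that add atoms: diphenylphosphoryl azide, [N-]=[N+]=NP(=O)(Oc1ccccc1)Oc1ccccc1; tert-butanol, CC(C)(C)O
Why: Curtius rearrangement of the acyl azide gives the isocyanate, which tert-butanol traps as the carbamate, the stable form of the 2-aminofuran.

Step 3
Reactants: 7 tert-butyl N-[5-(3-methylbut-2-en-1-yl)furan-2-yl]carbamate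
Product: 9 tert-butyl N-[5-(3-methylbut-2-en-1-yl)furan-2-yl]-N-[(tributylstannyl)methyl]carbamate, via sodium carbamate 8 (not isolated)
Conditions: NaH, DMF, 0 °C; Bu3SnCH2I, 0 °C → rt
Reagents that add atoms: tributyl(iodomethyl)stannane, CCCC[Sn](CCCC)(CCCC)CI
Why: The carbamate anion should be N-alkylated by the reactive primary iodide (SN2), which installs the carbon that becomes indole C2 as a stannane ready for tin–lithium exchange.

Step 4
Reactants: 10 3-hydroxy-3-methylbutanoic acid
Product: 12 3-methyl-3-(triethylsilyloxy)butanoic acid, via bis-silylated acid 11 (not isolated)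
Conditions: Et3SiOTf (2.2 equiv), 2,6-lutidine, CH2Cl2, 0 °C; then K2CO3, MeOH/H2O, 0 °C; work-up at pH 4–5
Reagents that add atoms: triethylsilyl triflate, CC[Si](CC)(CC)OS(=O)(=O)C(F)(F)F
Why: The silyl triflate silylates the hindered tertiary alcohol and the acid, and mild aqueous carbonate then cleaves only the labile silyl ester (silyl ether protection).

Step 5
Reactants: 12 3-methyl-3-(triethylsilyloxy)butanoic acid; 13 (S)-4-benzyloxazolidin-2-one
Product: 15 (S)-4-benzyl-3-[3-methyl-3-(triethylsilyloxy)butanoyl]oxazolidin-2-one, via mixed pivalic anhydride 14 (not isolated)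
Conditions: t-BuCOCl, Et3N, THF, −20 °C; then LiCl, 13, −20 °C → rt
Reagents that add atoms: none
Why: The mixed anhydride should acylate the oxazolidinone at the less hindered carbonyl under LiCl/Et3N activation (standard N-acylation of an Evans auxiliary).

Step 6
Reactants: 15 (S)-4-benzyl-3-[3-methyl-3-(triethylsilyloxy)butanoyl]oxazolidin-2-one
Product: 17 (S)-4-benzyl-3-[(2S)-2-(hydroxymethyl)-3-methyl-3-(triethylsilyloxy)butanoyl]oxazolidin-2-one, via chlorotitanium Z-enolate 16 (not isolated)
Conditions: TiCl4 (1.05 equiv), i-Pr2NEt, CH2Cl2, 0 °C; then 1,3,5-trioxane, TiCl4 (1.05 equiv), 0 °C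
Reagents that add atoms: 1,3,5-trioxane, C1OCOCO1
Why: In this Evans titanium-enolate hydroxymethylation the chelated Z-enolate is shielded on one face by the benzyl group, so TiCl4-activated formaldehyde should add from the opposite face and set the (S) centre.

Step 7
Reactants: 17 (S)-4-benzyl-3-[(2S)-2-(hydroxymethyl)-3-methyl-3-(triethylsilyloxy)butanoyl]oxazolidin-2-one
Product: 18 (2S)-2-(hydroxymethyl)-N-methoxy-N,3-dimethyl-3-(triethylsilyloxy)butanamide
Conditions: MeNH(OMe)·HCl, AlMe3, CH2Cl2, −10 → 0 °C; aq. potassium sodium tartrate work-up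
Reagents that add atoms: N,O-dimethylhydroxylamine hydrochloride, CNOC.Cl
Why: Weinreb transamination with the aluminium amide is directed to the exocyclic carbonyl by the free β-hydroxyl (as its aluminium alkoxide), so the auxiliary should be released without epimerisation.

Step 8
Reactants: 18 (2S)-2-(hydroxymethyl)-N-methoxy-N,3-dimethyl-3-(triethylsilyloxy)butanamide
Product: 19 (2S)-2-[(tert-butyldimethylsilyloxy)methyl]-N-methoxy-N,3-dimethyl-3-(triethylsilyloxy)butanamide
Conditions: t-BuMe2SiCl, imidazole, DMF, 0 °C → rt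
Reagents that add atoms: tert-butyldimethylsilyl chloride, CC(C)(C)[Si](C)(C)Cl
Why: The primary alcohol is silylated under standard conditions, which blocks it for the organometallic steps.

Step 9
Reactants: 19 (2S)-2-[(tert-butyldimethylsilyloxy)methyl]-N-methoxy-N,3-dimethyl-3-(triethylsilyloxy)butanamide
Product: 21 (4S)-4-[(tert-butyldimethylsilyloxy)methyl]-5-methyl-5-(triethylsilyloxy)hex-1-en-3-one, via magnesium-chelated tetrahedral adduct 20 (not isolated)
Conditions: CH2=CHMgBr, THF, −20 → 0 °C; inverse quench into cold 0.5 M HCl, immediate extraction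
Reagents that add atoms: vinylmagnesium bromide, C=C[Mg]Br
Why: In this Weinreb ketone synthesis the chelated adduct should prevent over-addition, and the cold acidic inverse quench keeps the liberated amine protonated so that it does not add to the enone.

Step 10
Reactants: 9 tert-butyl N-[5-(3-methylbut-2-en-1-yl)furan-2-yl]-N-[(tributylstannyl)methyl]carbamate; 21 (4S)-4-[(tert-butyldimethylsilyloxy)methyl]-5-methyl-5-(triethylsilyloxy)hex-1-en-3-one
Product: 23 tert-butyl N-{(3R)-3-[(tert-butyldimethylsilyloxy)methyl]-2-ethenyl-2-hydroxy-4-methyl-4-(triethylsilyloxy)pentyl}-N-[5-(3-methylbut-2-en-1-yl)furan-2-yl]carbamate (both C2 epimers), via N-Boc-aminomethyllithium 22 (not isolated)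
Conditions: n-BuLi, THF, −78 °C, 15 min; then 21, −78 °C; sat. aq. NH4Cl at −78 °C
Reagents that add atoms: none
Why: Tin–lithium exchange gives the dipole-stabilised α-amino organolithium, which should add 1,2 to the vinyl ketone at −78 °C; the existing centre is untouched and the new carbinol centre is left uncontrolled because it becomes the sp2 carbon C3.

Step 11
Reactants: 23 tert-butyl N-{(3R)-3-[(tert-butyldimethylsilyloxy)methyl]-2-ethenyl-2-hydroxy-4-methyl-4-(triethylsilyloxy)pentyl}-N-[5-(3-methylbut-2-en-1-yl)furan-2-yl]carbamate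
Product: 27 3-[(2S)-1-(tert-butyldimethylsilyloxy)-3-methyl-3-(triethylsilyloxy)butan-2-yl]-5-(3-methylbut-2-en-1-yl)-1H-indole, via oxa-bridged cycloadduct 24 (not isolated), via N-Boc-3-hydroxyindoline 25 (not isolated), via N-Boc-indole 26 (not isolated)
Conditions: o-dichlorobenzene (dilute), microwave, 180 °C, 30 min
Reagents that add atoms: none
Why: On heating, the electron-rich 2-(Boc-amino)furan (diene termini C7a and C5) and the tethered vinyl group undergo an intramolecular [4+2] cycloaddition that forms C3a–C7a and C4–C5 (24); the nitrogen lone pair then opens the C7a–O bridge, proton loss from C3a and loss of water across C4–C5 give the benzene ring (25), and a second loss of water across C2–C3 (26) followed by thermolysis of the Boc group gives the indole. The closest known reaction type is the microwave-promoted intramolecular Diels–Alder reaction of N-Boc-2-aminofurans that carry an allylic alcohol on a three-atom tether, which gives indoles by double dehydration. The five-membered ring (N1–C2–C3–C3a–C7a) is closed by the C3a–C7a bond as the ring fused through the three-atom tether, and the six-membered ring (C3a–C4–C5–C6–C7–C7a) is closed by the concerted formation of C3a–C7a and C4–C5. No stereocentre is created in the product, since the centres at C3, C3a, C5 and C7a of 24 all become sp2 on aromatisation, so both carbinol epimers converge. The step needs regiochemistry, which the tether fixes so that the furan C5 substituent becomes the indole C5 substituent; chemoselectivity for the tethered vinyl group over the prenyl alkene, which cannot reach the diene; and loss of the C3 hydroxyl toward C2 and not toward the side-chain methine. The last is expected because C2–H loss gives the aromatic pyrrole ring, while allylic strain holds the methine C–H of the branched side chain near the ring plane and orthogonal to the C3 p-orbital, so the (S) centre should be kept.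

Step 12
Reactants: 27 3-[(2S)-1-(tert-butyldimethylsilyloxy)-3-methyl-3-(triethylsilyloxy)butan-2-yl]-5-(3-methylbut-2-en-1-yl)-1H-indole
Product: 26 tert-butyl 3-[(2S)-1-(tert-butyldimethylsilyloxy)-3-methyl-3-(triethylsilyloxy)butan-2-yl]-5-(3-methylbut-2-en-1-yl)indole-1-carboxylate
Conditions: Boc2O, DMAP (cat.), MeCN, rt
Reagents that add atoms: di-tert-butyl dicarbonate, CC(C)(C)OC(=O)OC(=O)OC(C)(C)C
Why: DMAP-catalysed N-acylation restores the carbamate, which cannot be retained at 180 °C, and makes the indole electron-poor enough to survive the dioxirane oxidation that follows.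

Step 13
Reactants: 26 tert-butyl 3-[(2S)-1-(tert-butyldimethylsilyloxy)-3-methyl-3-(triethylsilyloxy)butan-2-yl]-5-(3-methylbut-2-en-1-yl)indole-1-carboxylate
Product: 28 tert-butyl 3-[(2S)-1-(tert-butyldimethylsilyloxy)-3-methyl-3-(triethylsilyloxy)butan-2-yl]-5-{[(2S)-3,3-dimethyloxiran-2-yl]methyl}indole-1-carboxylate
Conditions: L-fructose-derived Shi ketone (1,2:4,5-di-O-isopropylidene-β-L-erythro-2,3-hexodiulo-2,6-pyranose, 30 mol%), KHSO5 (as 2KHSO5·KHSO4·K2SO4), K2CO3, Bu4NHSO4 (cat.), Na2B4O7 buffer (pH about 10.5), MeCN/dimethoxymethane, 0 °C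
Reagents that add atoms: potassium peroxymonosulfate, [K+].[O-]S(=O)(=O)OO
Why: In the Shi asymmetric epoxidation the chiral dioxirane attacks the trisubstituted alkene through a spiro transition state; the L-fructose-derived ketone should give the (S) oxirane (the D-fructose ketone gives R) under reagent control, and the electron-rich alkene should react far faster than the N-Boc-indole.

Step 14
Reactants: 28 tert-butyl 3-[(2S)-1-(tert-butyldimethylsilyloxy)-3-methyl-3-(triethylsilyloxy)butan-2-yl]-5-{[(2S)-3,3-dimethyloxiran-2-yl]methyl}indole-1-carboxylate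
Product: 29 3-[(2S)-1-(tert-butyldimethylsilyloxy)-3-methyl-3-(triethylsilyloxy)butan-2-yl]-5-{[(2S)-3,3-dimethyloxiran-2-yl]methyl}-1H-indole
Conditions: K2CO3, MeOH, rt
Reagents that add atoms: none
Why: Methoxide should cleave the indole carbamate (the indolide is a good leaving group) while the silyl ethers and the hindered oxirane stay; the Boc group is removed before desilylation so that it cannot migrate to an alkoxide.

Step 15
Reactants: 29 3-[(2S)-1-(tert-butyldimethylsilyloxy)-3-methyl-3-(triethylsilyloxy)butan-2-yl]-5-{[(2S)-3,3-dimethyloxiran-2-yl]methyl}-1H-indole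
Product: 30 (2S)-2-(5-{[(2S)-3,3-dimethyloxiran-2-yl]methyl}-1H-indol-3-yl)-3-methylbutane-1,3-diol
Conditions: Bu4NF, THF, 0 °C → rt
Reagents that add atoms: none
Why: Fluoride should cleave both silyl ethers under basic, non-acidic conditions that the oxirane tolerates.

Step 16
Reactants: 30 (2S)-2-(5-{[(2S)-3,3-dimethyloxiran-2-yl]methyl}-1H-indol-3-yl)-3-methylbutane-1,3-diol; 31 oleic acid
Product: 33 (2S)-2-(5-{[(2S)-3,3-dimethyloxiran-2-yl]methyl}-1H-indol-3-yl)-3-hydroxy-3-methylbutyl (9Z)-octadec-9-enoate, via O-acylisourea 32 (not isolated)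
Conditions: DCC, DMAP (cat.), CH2Cl2, 0 °C → rt
Reagents that add atoms: none
Why: In this Steglich esterification the primary alcohol should be acylated much faster than the tertiary alcohol or the indole N–H, and the near-neutral medium spares the acid-labile oxirane and the Z alkene.

**Compound list**

1 | 2-furoic acid | OC(=O)c1ccco1 | starting material
2 | prenyl bromide (1-bromo-3-methylbut-2-ene) | CC(C)=CCBr | starting material
3 | lithium 5-lithiofuran-2-carboxylate (not isolated) | [Li]OC(=O)c1ccc([Li])o1 | intermediate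
4 | 5-(3-methylbut-2-en-1-yl)furan-2-carboxylic acid | CC(C)=CCc1ccc(C(=O)O)o1 | intermediate
5 | 5-(3-methylbut-2-en-1-yl)furan-2-carbonyl azide (not isolated) | CC(C)=CCc1ccc(o1)C(=O)N=[N+]=[N-] | intermediate
6 | 2-isocyanato-5-(3-methylbut-2-en-1-yl)furan (not isolated) | CC(C)=CCc1ccc(N=C=O)o1 | intermediate
7 | tert-butyl N-[5-(3-methylbut-2-en-1-yl)furan-2-yl]carbamate | CC(C)=CCc1ccc(NC(=O)OC(C)(C)C)o1 | intermediate
8 | sodium salt of carbamate 7 (not isolated) | [Na+].CC(C)=CCc1ccc(o1)[N-]C(=O)OC(C)(C)C | intermediate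
9 | tert-butyl N-[5-(3-methylbut-2-en-1-yl)furan-2-yl]-N-[(tributylstannyl)methyl]carbamate | CCCC[Sn](CCCC)(CCCC)CN(C(=O)OC(C)(C)C)c1ccc(CC=C(C)C)o1 | intermediate
10 | 3-hydroxy-3-methylbutanoic acid | CC(C)(O)CC(=O)O | starting material
11 | triethylsilyl 3-methyl-3-(triethylsilyloxy)butanoate (not isolated) | CC[Si](CC)(CC)OC(=O)CC(C)(C)O[Si](CC)(CC)CC | intermediate
12 | 3-methyl-3-(triethylsilyloxy)butanoic acid | CC[Si](CC)(CC)OC(C)(C)CC(=O)O | intermediate
13 | (S)-4-benzyloxazolidin-2-one | O=C1N[C@@H](Cc2ccccc2)CO1 | starting material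
14 | 3-methyl-3-(triethylsilyloxy)butanoic pivalic anhydride (not isolated) | CC[Si](CC)(CC)OC(C)(C)CC(=O)OC(=O)C(C)(C)C | intermediate
15 | (S)-4-benzyl-3-[3-methyl-3-(triethylsilyloxy)butanoyl]oxazolidin-2-one | CC[Si](CC)(CC)OC(C)(C)CC(=O)N1[C@@H](Cc2ccccc2)COC1=O | intermediate
16 | trichlorotitanium (Z)-enolate of 15 (not isolated) | Cl[Ti](Cl)(Cl)O/C(=C\C(C)(C)O[Si](CC)(CC)CC)N1[C@@H](Cc2ccccc2)COC1=O | intermediate
17 | (S)-4-benzyl-3-[(2S)-2-(hydroxymethyl)-3-methyl-3-(triethylsilyloxy)butanoyl]oxazolidin-2-one | OC[C@@H](C(C)(C)O[Si](CC)(CC)CC)C(=O)N1[C@@H](Cc2ccccc2)COC1=O | intermediate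
18 | (2S)-2-(hydroxymethyl)-N-methoxy-N,3-dimethyl-3-(triethylsilyloxy)butanamide | OC[C@@H](C(C)(C)O[Si](CC)(CC)CC)C(=O)N(C)OC | intermediate
19 | (2S)-2-[(tert-butyldimethylsilyloxy)methyl]-N-methoxy-N,3-dimethyl-3-(triethylsilyloxy)butanamide | CON(C)C(=O)[C@@H](CO[Si](C)(C)C(C)(C)C)C(C)(C)O[Si](CC)(CC)CC | intermediate
20 | bromomagnesium alkoxide of the tetrahedral vinyl adduct of 19 (not isolated) | C=CC(O[Mg]Br)(N(C)OC)[C@@H](CO[Si](C)(C)C(C)(C)C)C(C)(C)O[Si](CC)(CC)CC | intermediate
21 | (4S)-4-[(tert-butyldimethylsilyloxy)methyl]-5-methyl-5-(triethylsilyloxy)hex-1-en-3-one | C=CC(=O)[C@@H](CO[Si](C)(C)C(C)(C)C)C(C)(C)O[Si](CC)(CC)CC | intermediate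
22 | tert-butyl N-(lithiomethyl)-N-[5-(3-methylbut-2-en-1-yl)furan-2-yl]carbamate (not isolated) | [Li]CN(C(=O)OC(C)(C)C)c1ccc(CC=C(C)C)o1 | intermediate
23 | tert-butyl N-{(3R)-3-[(tert-butyldimethylsilyloxy)methyl]-2-ethenyl-2-hydroxy-4-methyl-4-(triethylsilyloxy)pentyl}-N-[5-(3-methylbut-2-en-1-yl)furan-2-yl]carbamate (both C2 epimers) | CC(C)(C)OC(=O)N(CC(O)(C=C)[C@@H](CO[Si](C)(C)C(C)(C)C)C(C)(C)O[Si](CC)(CC)CC)c1ccc(CC=C(C)C)o1 | intermediate
24 | tert-butyl 3-hydroxy-3-[(2R)-1-(tert-butyldimethylsilyloxy)-3-methyl-3-(triethylsilyloxy)butan-2-yl]-5-(3-methylbut-2-en-1-yl)-2,3,3a,4-tetrahydro-5,7a-epoxyindole-1(5H)-carboxylate (diastereomer mixture, not isolated) | CC(C)(C)OC(=O)N1CC(O)([C@@H](CO[Si](C)(C)C(C)(C)C)C(C)(C)O[Si](CC)(CC)CC)C2CC3(CC=C(C)C)C=CC12O3 | intermediate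
25 | tert-butyl 3-hydroxy-3-[(2R)-1-(tert-butyldimethylsilyloxy)-3-methyl-3-(triethylsilyloxy)butan-2-yl]-5-(3-methylbut-2-en-1-yl)-2,3-dihydroindole-1-carboxylate (both C3 epimers, not isolated) | CC(C)(C)OC(=O)N1CC(O)([C@@H](CO[Si](C)(C)C(C)(C)C)C(C)(C)O[Si](CC)(CC)CC)c2cc(CC=C(C)C)ccc12 | intermediate
26 | tert-butyl 3-[(2S)-1-(tert-butyldimethylsilyloxy)-3-methyl-3-(triethylsilyloxy)butan-2-yl]-5-(3-methylbut-2-en-1-yl)indole-1-carboxylate (transient in step 11, isolated in step 12) | CC(C)(C)OC(=O)n1cc([C@@H](CO[Si](C)(C)C(C)(C)C)C(C)(C)O[Si](CC)(CC)CC)c2cc(CC=C(C)C)ccc12 | intermediate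
27 | 3-[(2S)-1-(tert-butyldimethylsilyloxy)-3-methyl-3-(triethylsilyloxy)butan-2-yl]-5-(3-methylbut-2-en-1-yl)-1H-indole | CC(C)=CCc1ccc2[nH]cc([C@@H](CO[Si](C)(C)C(C)(C)C)C(C)(C)O[Si](CC)(CC)CC)c2c1 | intermediate
28 | tert-butyl 3-[(2S)-1-(tert-butyldimethylsilyloxy)-3-methyl-3-(triethylsilyloxy)butan-2-yl]-5-{[(2S)-3,3-dimethyloxiran-2-yl]methyl}indole-1-carboxylate | CC(C)(C)OC(=O)n1cc([C@@H](CO[Si](C)(C)C(C)(C)C)C(C)(C)O[Si](CC)(CC)CC)c2cc(C[C@@H]3OC3(C)C)ccc12 | intermediate
29 | 3-[(2S)-1-(tert-butyldimethylsilyloxy)-3-methyl-3-(triethylsilyloxy)butan-2-yl]-5-{[(2S)-3,3-dimethyloxiran-2-yl]methyl}-1H-indole | CC(C)(C)[Si](C)(C)OC[C@H](c1c[nH]c2ccc(C[C@@H]3OC3(C)C)cc12)C(C)(C)O[Si](CC)(CC)CC | intermediate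
30 | (2S)-2-(5-{[(2S)-3,3-dimethyloxiran-2-yl]methyl}-1H-indol-3-yl)-3-methylbutane-1,3-diol | OC[C@H](c1c[nH]c2ccc(C[C@@H]3OC3(C)C)cc12)C(C)(C)O | intermediate
31 | oleic acid ((9Z)-octadec-9-enoic acid) | CCCCCCCC/C=C\CCCCCCCC(=O)O | starting material
32 | O-oleoyl-N,N'-dicyclohexylisourea (not isolated) | CCCCCCCC/C=C\CCCCCCCC(=O)OC(=NC1CCCCC1)NC1CCCCC1 | intermediate
33 | (2S)-2-(5-{[(2S)-3,3-dimethyloxiran-2-yl]methyl}-1H-indol-3-yl)-3-hydroxy-3-methylbutyl (9Z)-octadec-9-enoate (CNP0291182.1) | CCCCCCCC/C=C\CCCCCCCC(=O)OC[C@H](c1c[nH]c2ccc(C[C@@H]3OC3(C)C)cc12)C(C)(C)O | target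

**Step count and risks**

Total step count: 16. Longest linear sequence: 13 steps (steps 4–16, from 3-hydroxy-3-methylbutanoic acid); the furan branch (steps 1–3) joins at step 10.

Steps most likely to fail:

1. Step 11. At 180 °C the tertiary benzylic C3–O bond may ionise, and the cation may lose the side-chain methine proton (the stereocentre is then scrambled on re-aromatisation) or fragment between the methine and the silyloxy-bearing carbon. Fallback: the cascade is interrupted. It sets out from 23, which is heated in toluene at about 150 °C in a sealed tube over solid K2CO3, where the sequence should stop at the N-Boc-3-hydroxyindoline 25, now isolated. Compound 25 is then dehydrated in a separate step with the Burgess reagent (methyl N-(triethylammoniosulfonyl)carbamate, THF, 50 °C), a syn-elimination through the sulfamate ester toward the unhindered C2–H bonds without a free cation, to give the N-Boc-indole 26. The route is rejoined at 26 (step 13), so the thermal Boc loss and step 12 are not needed; this fallback makes no compound outside the list (F0).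

2. Step 10. The organolithium may act as a base on the hindered, enolisable ketone 21 (with loss of silanolate from the enolate), may add in conjugate fashion, or the new alkoxide may attack the Boc carbonyl before the quench. Fallback: the order of bond formation is reversed so that the C3–vinyl bond is made last. It sets out from 9 and 19: the organolithium 22 is added to the Weinreb amide 19 (THF, −78 °C) to give the α-amino ketone tert-butyl N-{(3S)-3-[(tert-butyldimethylsilyloxy)methyl]-4-methyl-2-oxo-4-(triethylsilyloxy)pentyl}-N-[5-(3-methylbut-2-en-1-yl)furan-2-yl]carbamate F1. The vinylcerium reagent from CH2=CHMgBr and anhydrous CeCl3 (THF, −78 °C), which adds to enolisable ketones with little deprotonation, then gives 23, where the route is rejoined.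

3. Step 6. The excess TiCl4 may activate the tertiary silyloxy group, leading to elimination to the 3-methylbut-2-enoyl imide or to loss of the silyl ether before the enolate is trapped. Fallback: an alkylation without Lewis acid, setting out from 15. The sodium enolate (NaN(SiMe3)2, THF, −78 °C) is alkylated with benzyl chloromethyl ether, with the same facial sense as the aldol, to give (S)-4-benzyl-3-[(2S)-2-[(benzyloxy)methyl]-3-methyl-3-(triethylsilyloxy)butanoyl]oxazolidin-2-one F2. Hydrogenolysis (H2, Pd(OH)2 on carbon, EtOAc) then gives 17, where the route is rejoined.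

**Further compounds**

F0 | step 11 | none | none
F1 | step 10 | tert-butyl N-{(3S)-3-[(tert-butyldimethylsilyloxy)methyl]-4-methyl-2-oxo-4-(triethylsilyloxy)pentyl}-N-[5-(3-methylbut-2-en-1-yl)furan-2-yl]carbamate | CC(C)(C)OC(=O)N(CC(=O)[C@@H](CO[Si](C)(C)C(C)(C)C)C(C)(C)O[Si](CC)(CC)CC)c1ccc(CC=C(C)C)o1
F2 | step 6 | (S)-4-benzyl-3-[(2S)-2-[(benzyloxy)methyl]-3-methyl-3-(triethylsilyloxy)butanoyl]oxazolidin-2-one | c1ccccc1COC[C@@H](C(C)(C)O[Si](CC)(CC)CC)C(=O)N1[C@@H](Cc2ccccc2)COC1=O
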